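The Q that L has carried into E cannot stand in D as well, and the suspect step Q + L into E takes one Q per L, so the charges already say something about the end of each flask.

all flasks: Q 0.44 M

| charge | L | remark | time |
|---|---|---|---|
| amber | 0.053 M | run made earlier |  |
| teal | 0.51 M | run made earlier |  |
| larch | 0.0400 M |  | 10 d |
| maple | 0.0800 M |  | 10 d |
| ash | 0.200 M |  | 10 d |
| alder | 0.400 M |  | 10 d |

| run | time / d | D / % | Q / % |
|---|---|---|---|
| amber | 0.833 | 54.6 | 34.2 |
| amber | 1.67 | 66.2 | 21.5 |
| amber | 3.00 | 73.6 | 12.7 |
| amber | 5.00 | 78.2 | 9.1 |
| amber | 10.0 | 84.4 | 6.2 |
| teal | 0.833 | 6.1 | 0.4 |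
| teal | 2.50 | 3.3 | 0 |
| teal | 5.00 | 6.4 | 2.4 |
| teal | 8.00 | 6.1 | 0.5 |
| teal | 10.0 | 5.2 | 1.2 |

(readings scatter by 1 percentage point)

- a species is counted by the Q in it: one D counts as two
- on the list of suspects stand: 2 Q -> D; Q + L -> E
- "hardly changes" means that all values lie within two and a half points (for a concentration: within two and a half percent of the largest)

- amount of D at the end, in percent of the Q charged for larch, maple, ash, alder, in this order
- how the row runs (falls all the way / rises all the way / hardly changes / rises, then falls / falls, then rises)

In amber, L is 12.0% of the Q charged, and the part of the charge missing from D and Q is 11.2% at 0.833 d and 9.40% at 10.0 d. Each gap carries the scatter of two readings, so E looks made early and kept. But teal, with L at 116% of the Q charged, still shows D of 5.2% at 10.0 d, so in teal some D forms beside E, and a plain count is weakest where L comes close to Q.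

For larch, one minus L over Q gives 90.9%: this is the spare fraction, the part of the Q charged that remains after L, the limiting reagent of that step, has taken one Q each. D at the end is then the spare fraction less the Q still left, and amber's 6.2% at the same time is carried over as an assumption. That reckoning gives larch 84.7%, maple 75.6% and ash 48.3%. Alder's spare fraction is 9.09%, so its D is reckoned between teal's D and that figure, and the row falls.

The forecast gives 86%, 77%, 49% and 8%, falls all the way, holding that “each L removes one Q quickly and E persists”; at maple it stands 1.4 percentage points above this reckoning.

The flasks give 86.3%, 77.2%, 50.1% and 9.14%, falls all the way, and the forecast holds within its margin.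

    2 Q → D (k = 0.0970 M⁻¹ h⁻¹)
    Q + L → E (k = 2.10 M⁻¹ h⁻¹)

In larch, half of the turnover of Q + L into E is done by 0.797 h, whereas the turning of two Q into D needs 0.474 d for its half, and the ratio of Q used by the turning of two Q into D to Q used by Q + L into E climbs from 1.0 at the start to 460 at 0.474 d. At the end, larch's D and Q add up to 90.9% against its spare fraction of 90.9%, and ash's add up to 54.5% against a spare fraction of 54.5%.

(The earlier runs and the new flask are simulated with made-up constants.)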